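The earlier runs and the new flask are simulated from invented constants; the scatter is artificial.

In a one-step world the starting complex is a single peak whose fraction left halves at a steady pace, and that pace follows the ligand present.

| flask | starting complex | incoming ligand | capture agent | remark | time |
|---|---|---|---|---|---|
| zeta | 0.50 mM | 1.5 equiv | 0.038 mM | run made earlier |  |
| alpha | 0.50 mM | 1.5 equiv | 0.013 mM | run made earlier |  |
| red | 0.50 mM | 1.50 equiv | 0.0250 mM |  | 6.0 min |
| amber | 0.50 mM | 2.50 equiv | 0.0250 mM |  | 6.0 min |
| violet | 0.50 mM | 4.00 equiv | 0.0250 mM |  | 6.0 min |

| run | time / s | complex with two exchanged / % | starting complex / % |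
|---|---|---|---|
| zeta | 20.0 | 2.3 | 65.5 |
| zeta | 40.0 | 7.2 | 44.9 |
| zeta | 60.0 | 10.2 | 33.2 |
| zeta | 80.0 | 15.7 | 25.7 |
| zeta | 120 | 20.0 | 16.2 |
| alpha | 20.0 | 2.5 | 64.1 |
| alpha | 40.0 | 7.7 | 44.9 |
| alpha | 60.0 | 11.1 | 32.5 |
| alpha | 80.0 | 14.5 | 26.1 |
| alpha | 120 | 19.5 | 16.3 |

(each reading ± 0.5 percentage points)

1. which of these holds the largest part of the starting complex at the end of red (complex with two exchanged / complex with one exchanged / complex with three exchanged / starting complex)
2. which of these holds the largest part of the starting complex at the end of amber (complex with two exchanged / complex with one exchanged / complex with three exchanged / starting complex)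
3. which of these holds the largest part of the starting complex at the end of violet (complex with two exchanged / complex with one exchanged / complex with three exchanged / starting complex)
4. final complex with two exchanged in violet, as a percentage of the starting complex charged

- a reading or a percentage of complex with two exchanged counts all its forms, free or not
- no earlier run changes the charge of incoming ligand; that part of a forecast is a guess
- a reading of starting complex is of its free form alone

Zeta's first reading, 65.5% left at 20.0 s, gives a pseudo-first-order half-life of 32.8 s at 1.5 equiv. Alpha, with 0.013 mM of capture agent against zeta's 0.038 mM, reads 44.9% at 40.0 s, and zeta reads 44.9%, so capture agent is set aside here.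

The flask is not one-step. Taking the second exchange as a third as fast and working from the fraction left gives 7.59% of complex with two exchanged at 40.0 s, against zeta's reading of 7.2%. The third exchange is assumed equally slow.

In violet each complex can take 3 ligands, so the 4.00 equiv charged leaves a floor of 1.00 equiv. At that floor complex with two exchanged is reckoned to halve in 147 s. With the first exchange taken as done at once and the two later steps as equal, complex with two exchanged peaks at 36.8%, one later lifetime in. With ligand taken midway between charge and floor, that comes at 1.42 min. Halving from there to 6.0 min leaves 10.1%.

The weak link is the floor. Complex with two exchanged still owes one ligand, and complex with one exchanged, taken as half as abundant, owes two, so ligand late in violet is reckoned near 1.20 equiv. The tail half-life, the time in which complex with two exchanged halves late in violet at that ligand level, becomes 123 s. This reckoning therefore commits to 7.78%.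

The forecast names complex with one exchanged, complex with two exchanged and complex with three exchanged for red, amber and violet and, differing from this reckoning, puts complex with two exchanged in violet at 14% (range 8% to 24%), with “ligand remains in excess and three-exchanged dominates”.

The flasks give complex with one exchanged, complex with three exchanged and complex with three exchanged, and 8.65% of complex with two exchanged in violet.

    2 starting complex → homo dimer (k = 0.103 M⁻¹ s⁻¹)
    complex with one exchanged + incoming ligand → leaving ligand + complex with two exchanged (k = 11.8 M⁻¹ s⁻¹)
    starting complex + complex with two exchanged ⇌ idle adduct, settled at all times (K = 11000 M⁻¹)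
    starting complex + incoming ligand → leaving ligand + complex with one exchanged (k = 30.3 M⁻¹ s⁻¹)
    complex with two exchanged + incoming ligand → leaving ligand + complex with three exchanged (k = 14.9 M⁻¹ s⁻¹)
    complex with one exchanged + capture agent → trapped intermediate (k = 9.21 M⁻¹ s⁻¹)

In violet the first exchange had 89% of its turnover to the asked time behind it by 1.20 min. The exchange from two to three had done half of its turnover to the asked time by 2.11 min, and 30% of the ligand charge remained at 6.00 min. Stepping back 2.00 min from violet's end, the tail half-life gives 17.0%. The same flask read at 4.0 min holds 16.4%.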